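**Plan**

1. Locants: side chain C1–C5 (C3 = carbinol) on quaternary C6, which also bears C7 (CH2OH); C8; C9, C10; alkene C11=C12; C13; C14, C15; C16 (CO2Me); C17; quaternary C18; C19–N(CH3)–C21. Ring A = piperidine (N, C19, C18, C6, C8, C21); ring B = seven-membered (C6, C8, C9, C10, C11, C12, C18); ring C = cyclopentane (C12, C13, C16, C17, C18); ring D = cyclopentene (C11–C15).
2. Cuts, last bond first: C4–C5 and the C3 carbinol (olefination, ketone reduction); C6–C7 (aldol) and C6–C5 (ketone homologation); ring D at C13–C14 by electrocyclisation of a C11 divinyl carbinol (C11–C15 from a vinyl nucleophile); ring B at C8–C9 (Michael), C11 from CO; ring A at C6–C8 (Dieckmann), N–C21 (aza-Michael), C18–C19 (Mannich); ring C by Dieckmann.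
3. Forward ring order: C, then A (spiro at C18), then B (bridge C12 to C8), then D last; CH2OH and the side chain are then built on the C6 ketone of the finished skeleton.
4. Feature used by the key event: ring D is a cyclopentene whose alkene C11=C12 is shared with ring B and whose one sp3 fusion carbon C13 is vinylogous to the C16 ester. Its five carbons map onto the pentadienyl cation C13=C12–C11(+)–C15=C14, which ring B holds in the U shape (C10 and C18 cis), and the ester draws the diene to C11=C12/C13=C16.
5. Stereochemistry: C18 by a catalytic asymmetric Mannich reaction; C8 forced by the bridge; C6 by face-selective hydroxymethylation of the bridge enolate; C13 and C16 together by syn hydrogenation anti to the C6 substituents; C3 by CBS reduction.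

Key step: step 11

Remarks on the chemistry:
- C16 is an uncontrolled, inconsequential centre from 2 to 13 and is written without configuration; it is planarised in step 11 and set in step 16. C8 in 8 and 9, C11 in 13 and C6 in 16 and 17 are likewise transient and left undefined.
- 12 and 13 are written as the ketone-conjugated C12=C13 isomers; the ester-conjugated C13=C16 isomer would reach the same cation in step 11 by way of the triene.
- The pseudo-enantiomer of the catalyst in step 2 is chosen so that the drawn configuration is formed. The sense of induction in step 18 is assigned by the usual models; the enantiomeric catalyst is taken if the sense is opposite.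
- 1 is taken as commercial.

**Route**

Step 1
Reactants: 1 trimethyl butane-1,2,4-tricarboxylate
Product: 2 dimethyl 4-oxocyclopentane-1,3-dicarboxylate
Conditions: NaOMe (1.1 equiv), MeOH–toluene, reflux; AcOH
Reagents that add atoms: none
Why: Dieckmann condensation in which the enolate next to the 4-ester closes on the 1-ester; the reversible conditions should favour the less congested 2,4-disubstituted cyclopentanone, held as its stabilised enolate.

Step 2
Reactants: 2 dimethyl 4-oxocyclopentane-1,3-dicarboxylate
Product: 3 dimethyl (1S)-1-{[(tert-butoxycarbonyl)amino]methyl}-2-oxocyclopentane-1,4-dicarboxylate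
Conditions: [3,5-bis(trifluoromethyl)phenyl]thiourea of 9-amino-9-deoxy-epi-quinine or 9-amino-9-deoxy-epi-quinidine (10 mol%, whichever pseudo-enantiomer delivers 3), aq. Na2CO3, CH2Cl2, 0 °C
Reagents that add atoms: tert-butyl N-[(4-methylbenzenesulfonyl)methyl]carbamate, CC1=CC=C(C=C1)S(=O)(=O)CNC(=O)OC(C)(C)C
Why: Organocatalytic asymmetric Mannich reaction of a cyclic β-keto ester with the N-Boc formaldimine released in situ from the amido sulfone; the bifunctional catalyst binds the enol and shields one face, which should set the C18 quaternary centre as (S).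

Step 3
Reactants: 3 dimethyl (1S)-1-{[(tert-butoxycarbonyl)amino]methyl}-2-oxocyclopentane-1,4-dicarboxylate
Product: 5 dimethyl (1S)-1-({[3-(tert-butoxy)-3-oxopropyl]amino}methyl)-2-oxocyclopentane-1,4-dicarboxylate, via ammonium trifluoroacetate 4 (not isolated)
Conditions: CF3CO2H, CH2Cl2, rt; evaporate; Et3N, MeOH, rt
Reagents that add atoms: tert-butyl acrylate, C=CC(=O)OC(C)(C)C
Why: Acidolysis of the carbamate, then aza-Michael addition of the neopentylic primary amine, which should stop at mono-addition for steric reasons.

Step 4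
Reactants: 5 dimethyl (1S)-1-({[3-(tert-butoxy)-3-oxopropyl]amino}methyl)-2-oxocyclopentane-1,4-dicarboxylate
Product: 6 dimethyl (1S)-1-({[3-(tert-butoxy)-3-oxopropyl](methyl)amino}methyl)-2-oxocyclopentane-1,4-dicarboxylate
Conditions: 37% aq. HCHO, NaBH(OAc)3, ClCH2CH2Cl, rt
Reagents that add atoms: formaldehyde, C=O
Why: Reductive amination; the acetoxyborohydride reduces the iminium ion and leaves the ketone and the esters untouched.

Step 5
Reactants: 6 dimethyl (1S)-1-({[3-(tert-butoxy)-3-oxopropyl](methyl)amino}methyl)-2-oxocyclopentane-1,4-dicarboxylate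
Product: 7 dimethyl (1S)-1-({[3-(tert-butoxy)-3-oxopropyl](methyl)amino}methyl)-2-[(trifluoromethanesulfonyl)oxy]cyclopent-2-ene-1,4-dicarboxylate
Conditions: KHMDS (1.05 equiv), THF, −78 °C; then PhNTf2, −78 to −20 °C
Reagents that add atoms: N-phenylbis(trifluoromethanesulfonimide), O=S(=O)(N(c1ccccc1)S(=O)(=O)C(F)(F)F)C(F)(F)F
Why: Kinetic enolate O-triflation; the ketone can enolise only toward C13 because C18 is quaternary, and a ketone α-CH2 is deprotonated faster than the ester α-positions, so the C12=C13 enol triflate should form regiospecifically.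

Step 6
Reactants: 7 dimethyl (1S)-1-({[3-(tert-butoxy)-3-oxopropyl](methyl)amino}methyl)-2-[(trifluoromethanesulfonyl)oxy]cyclopent-2-ene-1,4-dicarboxylate
Product: 8 9-tert-butyl 3-methyl (5S)-7-methyl-10-oxo-1-[(trifluoromethanesulfonyl)oxy]-7-azaspiro[4.5]dec-1-ene-3,9-dicarboxylate
Conditions: LiHMDS (3 equiv), THF, −78 to 0 °C; AcOH
Reagents that add atoms: none
Why: Dieckmann condensation; the tert-butyl ester enolate (C8) acylates the methyl ester on C18 through a six-membered transition state to close ring A as the piperidin-4-one, the other closures leading to four- or eight-membered rings.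

Step 7
Reactants: 8 9-tert-butyl 3-methyl (5S)-7-methyl-10-oxo-1-[(trifluoromethanesulfonyl)oxy]-7-azaspiro[4.5]dec-1-ene-3,9-dicarboxylate
Product: 10 methyl (5S)-7-methyl-10-oxo-1-[(trifluoromethanesulfonyl)oxy]-7-azaspiro[4.5]dec-1-ene-3-carboxylate, via β-keto acid 9 (not isolated)
Conditions: CF3CO2H–CH2Cl2 (1:3), rt, then 40 °C; aq. NaHCO3
Reagents that add atoms: none
Why: Acidolysis of the tert-butyl ester and decarboxylation of the β-keto acid under non-nucleophilic conditions that should spare the enol triflate and the methyl ester.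

Step 8
Reactants: 10 methyl (5S)-7-methyl-10-oxo-1-[(trifluoromethanesulfonyl)oxy]-7-azaspiro[4.5]dec-1-ene-3-carboxylate
Product: 11 methyl (5R)-7-methyl-10-oxo-1-(prop-2-enoyl)-7-azaspiro[4.5]dec-1-ene-3-carboxylate
Conditions: Pd(PPh3)4 (5 mol%), LiCl (3 equiv), CO (1 atm), THF, 55 °C
Reagents that add atoms: carbon monoxide, [C-]#[O+]; tributyl(vinyl)stannane, C=C[Sn](CCCC)(CCCC)CCCC
Why: Carbonylative Stille coupling (oxidative addition of the enol triflate to zerovalent palladium, CO insertion, vinyl transfer from tin) gives the cross-conjugated dienone, with C11 coming from CO.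

Step 9
Reactants: 11 methyl (5R)-7-methyl-10-oxo-1-(prop-2-enoyl)-7-azaspiro[4.5]dec-1-ene-3-carboxylate
Product: 12 tricyclic enone (rings A, B, C)
Conditions: 1,8-diazabicyclo[5.4.0]undec-7-ene (0.3 equiv), MeCN, 0.005 M, 0 °C to rt
Reagents that add atoms: none
Why: Intramolecular Michael addition (7-endo-trig): the C6 ketone can enolise only toward C8, and C8 can reach only the terminal carbon C9 of the vinyl ketone once C12 is axial on the piperidone, so ring B closes and the bridge fixes C8 relative to C18.

Step 10
Reactants: 12 tricyclic enone (rings A, B, C)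
Product: 13 tricyclic C11 divinyl carbinol
Conditions: CeCl3, THF, −78 °C; aq. NH4Cl
Reagents that add atoms: vinylmagnesium bromide, C=C[Mg]Br
Why: Organocerium 1,2-addition to the conjugated C11 ketone; the C6 ketone between the two bridgeheads and the ester should not react, and the configuration at C11 is irrelevant.

Step 11
Reactants: 13 tricyclic C11 divinyl carbinol
Product: 15 tetracyclic dienoate (C11=C12, C13=C16), via cyclopentadiene 14 (not isolated)
Conditions: TsOH·H2O (2.5 equiv), CH2Cl2, 0 °C to rt; then 1,8-diazabicyclo[5.4.0]undec-7-ene (4 equiv), rt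
Reagents that add atoms: none
Why: Acid ionises the tertiary bis-allylic alcohol to the pentadienyl cation C13=C12–C11(+)–C15=C14, which closes by thermal conrotatory 4π electrocyclisation (C13–C14 bond) to the cyclopentenyl cation of ring D; proton loss gives cyclopentadiene 14, and acid–base equilibration moves the diene into conjugation with the ester to give 15. The closest known reaction type is the acid-mediated dehydrative (Nazarov-type) cyclisation of divinyl carbinols to cyclopentadienes, as in the preparation of pentamethylcyclopentadiene. Ring D closes in the electrocyclic mode (five-atom, 4π, conrotatory) and not by a polar attack, so the stereoelectronic bar to a 5-endo closure between coplanar sp2 atoms does not apply. No stereocentre survives the step: C13 is formed and then planarised, C16 loses its uncontrolled configuration, and both are set together in step 16. The step needs positional selectivity for the C11=C12/C13=C16 diene and must outrun plain elimination; the C16 ester secures the first (the fully substituted dienoate is the thermodynamic sink), and ring B secures the second by holding C10 and C18 cis, which locks C13 and C15 on one side of the C11–C12 bond in the U shape, while eliminations to trienes are reversible in acid. The C6 ketone is inert because it cannot enolise toward either bridgehead.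

Step 12
Reactants: 15 tetracyclic dienoate (C11=C12, C13=C16)
Product: 16 C6 spiro-epoxide
Conditions: KHMDS, THF, −10 °C
Reagents that add atoms: trimethylsulfonium iodide, C[S+](C)C.[I-]
Why: Corey–Chaykovsky epoxidation; the small sulfonium ylide adds to the only ketone, and the tetrasubstituted dienoate should be too hindered for conjugate addition.

Step 13
Reactants: 16 C6 spiro-epoxide
Product: 17 C6 carbaldehyde
Conditions: BF3·OEt2 (2.2 equiv), CH2Cl2, −78 to −20 °C; aq. NaHCO3
Reagents that add atoms: none
Why: Meinwald rearrangement; Lewis-acid opening toward the tertiary C6 cation and 1,2-hydride shift from the CH2–O carbon give the aldehyde (its carbon becomes C5), C6 being left uncontrolled because it is planarised in the next step.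

Step 14
Reactants: 17 C6 carbaldehyde
Product: 18 C6 quaternary hydroxy aldehyde
Conditions: 37% aq. HCHO (3 equiv), K2CO3 (0.5 equiv), MeOH, 0 °C to rt
Reagents that add atoms: formaldehyde, C=O
Why: Crossed aldol hydroxymethylation of the only enolisable aldehyde; formaldehyde should enter the C6 enolate on the ring B face (sp2 C12 carries no syn-axial hydrogen, C9 one) and not on the piperidine face (two axial C–H bonds at C19 and C21), which places CH2OH syn to the carbocyclic bridge as in the target.

Step 15
Reactants: 18 C6 quaternary hydroxy aldehyde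
Product: 19 benzyl ether aldehyde
Conditions: TfOH (1.2 equiv), CH2Cl2–cyclohexane, 0 °C
Reagents that add atoms: benzyl 2,2,2-trichloroacetimidate, N=C(OCc1ccccc1)C(Cl)(Cl)Cl
Why: Acid-catalysed O-benzylation with the trichloroacetimidate; there is no base to start a retro-aldol, and the protonated amine cannot be alkylated.

Step 16
Reactants: 19 benzyl ether aldehyde
Product: 20 C13,C16-dihydro aldehyde
Conditions: H2 (50 bar), [Ir(cod)(PCy3)(py)][B(3,5-(CF3)2C6H3)4] (10 mol%), CF3CO2H (1.1 equiv), CH2Cl2, rt; aq. NaHCO3
Reagents that add atoms: none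
Why: Homogeneous cationic-iridium hydrogenation of the ester-conjugated tetrasubstituted alkene; H2 is delivered syn to C13 and C16 from the ring C face that carries C19, because the C6 quaternary carbon with its CH2OBn group covers the other face, and the C11=C12 alkene buried between rings B and D next to C18 should survive.

Step 17
Reactants: 20 C13,C16-dihydro aldehyde
Product: 21 (E)-enone
Conditions: LiCl, iPr2NEt, MeCN, rt to 40 °C
Reagents that add atoms: dimethyl (2-oxobutyl)phosphonate, CCC(=O)CP(=O)(OC)OC
Why: Horner–Wadsworth–Emmons olefination under mild lithium chloride–amine conditions, which should give the (E)-enone without epimerising C16.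

Step 18
Reactants: 21 (E)-enone
Product: 22 (3S)-allylic alcohol
Conditions: (R)-1-methyl-3,3-diphenyltetrahydro-1H,3H-pyrrolo[1,2-c][1,3,2]oxazaborole (0.3 equiv), catecholborane, toluene, −78 °C; MeOH, then aq. NaOH
Reagents that add atoms: none
Why: Corey–Bakshi–Shibata reduction under reagent control; with alkenyl as the large and ethyl as the small group the (R)-catalyst should give the (S)-carbinol.

Step 19
Reactants: 22 (3S)-allylic alcohol
Product: 23 CNP0291564.1
Conditions: H2 (1 atm), Pd(OH)2/C, EtOH, rt
Reagents that add atoms: none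
Why: Heterogeneous hydrogenation saturates the disubstituted C4=C5 alkene and cleaves the benzyl ether by hydrogenolysis, while the tetrasubstituted C11=C12 alkene should stay.

**Compound list**

1 | trimethyl butane-1,2,4-tricarboxylate | COC(=O)CC(CCC(=O)OC)C(=O)OC | starting material
2 | dimethyl 4-oxocyclopentane-1,3-dicarboxylate (ring C: C12 ketone, esters on C18 and C16) | COC(=O)C1CC(C(=O)OC)C(=O)C1 | intermediate
3 | dimethyl (1S)-1-{[(tert-butoxycarbonyl)amino]methyl}-2-oxocyclopentane-1,4-dicarboxylate | COC(=O)C1C[C@@](CNC(=O)OC(C)(C)C)(C(=O)OC)C(=O)C1 | intermediate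
4 | dimethyl (1S)-1-(ammoniomethyl)-2-oxocyclopentane-1,4-dicarboxylate trifluoroacetate | COC(=O)C1C[C@@](C[NH3+])(C(=O)OC)C(=O)C1.[O-]C(=O)C(F)(F)F | intermediate (not isolated)
5 | dimethyl (1S)-1-({[3-(tert-butoxy)-3-oxopropyl]amino}methyl)-2-oxocyclopentane-1,4-dicarboxylate | COC(=O)C1C[C@@](CNCCC(=O)OC(C)(C)C)(C(=O)OC)C(=O)C1 | intermediate
6 | dimethyl (1S)-1-({[3-(tert-butoxy)-3-oxopropyl](methyl)amino}methyl)-2-oxocyclopentane-1,4-dicarboxylate | COC(=O)C1C[C@@](CN(C)CCC(=O)OC(C)(C)C)(C(=O)OC)C(=O)C1 | intermediate
7 | dimethyl (1S)-1-({[3-(tert-butoxy)-3-oxopropyl](methyl)amino}methyl)-2-[(trifluoromethanesulfonyl)oxy]cyclopent-2-ene-1,4-dicarboxylate | COC(=O)C1C[C@@](CN(C)CCC(=O)OC(C)(C)C)(C(=O)OC)C(OS(=O)(=O)C(F)(F)F)=C1 | intermediate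
8 | 9-tert-butyl 3-methyl (5S)-7-methyl-10-oxo-1-[(trifluoromethanesulfonyl)oxy]-7-azaspiro[4.5]dec-1-ene-3,9-dicarboxylate (rings C and A, spiro at C18) | COC(=O)C1C[C@]2(CN(C)CC(C(=O)OC(C)(C)C)C2=O)C(OS(=O)(=O)C(F)(F)F)=C1 | intermediate
9 | (5S)-3-(methoxycarbonyl)-7-methyl-10-oxo-1-[(trifluoromethanesulfonyl)oxy]-7-azaspiro[4.5]dec-1-ene-9-carboxylic acid | COC(=O)C1C[C@]2(CN(C)CC(C(O)=O)C2=O)C(OS(=O)(=O)C(F)(F)F)=C1 | intermediate (not isolated)
10 | methyl (5S)-7-methyl-10-oxo-1-[(trifluoromethanesulfonyl)oxy]-7-azaspiro[4.5]dec-1-ene-3-carboxylate | COC(=O)C1C[C@]2(CN(C)CCC2=O)C(OS(=O)(=O)C(F)(F)F)=C1 | intermediate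
11 | methyl (5R)-7-methyl-10-oxo-1-(prop-2-enoyl)-7-azaspiro[4.5]dec-1-ene-3-carboxylate | COC(=O)C1C[C@]2(CN(C)CCC2=O)C(C(=O)C=C)=C1 | intermediate
12 | tricyclic enone: N-methylpiperidin-4-one (C6 ketone) bridged from C8 to C18 by C9–C10–C11(=O)–C12; ring C cyclopentene C12=C13 with CO2Me on C16; C18 and C8 as in the target | COC(=O)C1C[C@]23CN(C)C[C@H](CCC(=O)C2=C1)C3=O | intermediate
13 | tertiary alcohol of 12 at C11 bearing the vinyl group C15=C14 | COC(=O)C1C[C@]23CN(C)C[C@H](CCC(O)(C=C)C2=C1)C3=O | intermediate
14 | tetracyclic cyclopentadiene: ring D closed, alkenes C11=C15 and C12=C13, C6 ketone | O=C1[C@H]2CCC3=CCC4=C3[C@@]1(CN(C)C2)CC4C(=O)OC | intermediate (not isolated)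
15 | tetracyclic dienoate: alkenes C11=C12 and C13=C16 (CO2Me on C16), C6 ketone | O=C1[C@H]2CCC3=C4C(CC3)=C(C(=O)OC)C[C@]41CN(C)C2 | intermediate
16 | spiro-epoxide of 15 at C6 | C1OC12[C@H]3CCC4=C5C(CC4)=C(C(=O)OC)C[C@]52CN(C)C3 | intermediate
17 | C6 carbaldehyde (C6–H; aldehyde carbon = C5) | O=CC1[C@H]2CCC3=C4C(CC3)=C(C(=O)OC)C[C@]41CN(C)C2 | intermediate
18 | C6 quaternary hydroxy aldehyde: C5 aldehyde on the piperidine face, C7 CH2OH on the ring B face | O=C[C@]1(CO)[C@H]2CCC3=C4C(CC3)=C(C(=O)OC)C[C@]41CN(C)C2 | intermediate
19 | O-benzyl ether of 18 | O=C[C@]1(COCc5ccccc5)[C@H]2CCC3=C4C(CC3)=C(C(=O)OC)C[C@]41CN(C)C2 | intermediate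
20 | 19 with C13=C16 reduced: H on C13 and C16 cis, as in the target | O=C[C@]1(COCc5ccccc5)[C@H]2CCC3=C4[C@@H](CC3)[C@@H](C(=O)OC)C[C@]41CN(C)C2 | intermediate
21 | (E)-enone: C4=C5 alkene, C3 ketone, ethyl end | CCC(=O)/C=C/[C@]1(COCc5ccccc5)[C@H]2CCC3=C4[C@@H](CC3)[C@@H](C(=O)OC)C[C@]41CN(C)C2 | intermediate
22 | (3S)-allylic alcohol of 21 | CC[C@H](O)/C=C/[C@]1(COCc5ccccc5)[C@H]2CCC3=C4[C@@H](CC3)[C@@H](C(=O)OC)C[C@]41CN(C)C2 | intermediate
23 | CNP0291564.1 | CC[C@H](O)CC[C@]1(CO)[C@H]2CCC3=C4[C@@H](CC3)[C@@H](C(=O)OC)C[C@]41CN(C)C2 | target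

**Step count and risks**

Total steps: 19. Longest linear sequence: 19 (the route is linear).

Steps most likely to fail:

Step 14. Formaldehyde may attack the bridge enolate from the piperidine face, or the aldehyde may be consumed by crossed Cannizzaro reduction. The fallback swaps the roles of the two C6 substituents and sets out from 17. Michael addition of the C6 enolate to acrolein (1,8-diazabicyclo[5.4.0]undec-7-ene, MeCN) brings in the three-carbon unit on the face the one-carbon unit would have taken and turns the existing aldehyde into C7, giving dialdehyde F1. Hydrogenation as in step 16 gives dihydro dialdehyde F2. Chemoselective enantioselective ethylation of the unhindered aldehyde (ZnEt2, Ti(OiPr)4, (1R,2R)-N,N′-bis(trifluoromethanesulfonyl)cyclohexane-1,2-diamine) gives hydroxy aldehyde F3, and NaBH4 reduction comes back to the route at 23.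

Step 9. Intermolecular Michael addition and oligomerisation of the vinyl ketone may outrun the strained seven-membered closure. The fallback sets out from 10. Conjugate addition of its C8 enolate to acrolein gives keto aldehyde F4. Intramolecular Nozaki–Hiyama–Kishi coupling of the enol triflate with the aldehyde (CrCl2, NiCl2 cat., DMSO, high dilution; C8 equilibrates through the ketone) closes ring B as allylic alcohol F5. Oxidation with 1,1,1-triacetoxy-1,1-dihydro-1,2-benziodoxol-3(1H)-one comes back to the route at 12.

Step 13. A Wagner–Meerwein 1,2-shift of a C18 substituent to the C6 cation (the new C18 cation would be allylic) may compete with the hydride shift. The fallback sets out from 15. Wittig reaction with Ph3P=CHOMe gives methyl enol ether F6, and hydrolysis (aq. HCl, THF) comes back to the route at 17.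

Further compounds
F1 | step 14 | dialdehyde: C6 bears CHO (C7, ring B face) and CH2CH2CHO (piperidine face), dienoate intact | O=CCC[C@]1(C=O)[C@H]2CCC3=C4C(CC3)=C(C(=O)OC)C[C@]41CN(C)C2
F2 | step 14 | dihydro dialdehyde: F1 with C13=C16 reduced, H on C13 and C16 as in the target | O=CCC[C@]1(C=O)[C@H]2CCC3=C4[C@@H](CC3)[C@@H](C(=O)OC)C[C@]41CN(C)C2
F3 | step 14 | hydroxy aldehyde: (3S)-carbinol side chain complete, C7 still CHO | CC[C@H](O)CC[C@]1(C=O)[C@H]2CCC3=C4[C@@H](CC3)[C@@H](C(=O)OC)C[C@]41CN(C)C2
F4 | step 9 | keto aldehyde: 10 carrying CH2CH2CHO on C8 | COC(=O)C1C[C@]2(CN(C)CC(CCC=O)C2=O)C(OS(=O)(=O)C(F)(F)F)=C1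
F5 | step 9 | tricyclic allylic alcohol: 12 with C11–OH in place of the C11 ketone | COC(=O)C1C[C@]23CN(C)C[C@H](CCC(O)C2=C1)C3=O
F6 | step 13 | methyl enol ether: 15 with C6=CH–OCH3 in place of the C6 ketone | COC=C1[C@H]2CCC3=C4C(CC3)=C(C(=O)OC)C[C@]41CN(C)C2
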